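The only ring of jaspaquinol, the 2,6,6-trimethylcyclohexene (C1 bears the chain, C2 the vinylic methyl, C6 the gem-dimethyl pair), contains a Diels–Alder retron: the tetrasubstituted C1=C2 alkene lies between methylene C3 and quaternary C6. The route therefore adds a two-carbon dienophile, phenyl vinyl sulfone as an ethylene equivalent, across an acyclic 1,1-dimethyl-2,3-disubstituted butadiene that carries a phenylsulfonylmethyl handle, forming C3–C4 and C5–C6 in one operation. The handle then couples the ring to an arylated geranyl bromide, a single reduction strips both sulfonyl groups, and oxidative demethylation with reduction unmasks the hydroquinone.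

Key step: step 3

Remark: jaspaquinol has no stereocentre, so only the two E trisubstituted alkenes need to be secured; cycloadduct 6 is drawn as the sulfonyl regioisomer expected on electronic grounds, and the other regioisomer would converge on 15 all the same.

Step 1
Reactants: 1 2-methylbut-3-yn-2-ol
Product: 3 [(3-methylbuta-1,2-dien-1-yl)sulfonyl]benzene, via propargylic sulfinate ester 2 (not isolated)
Conditions: PhS(O)Cl, pyridine, CH2Cl2, –20 °C to 0 °C; aqueous wash; then MeCN, 80 °C
Reagents that add atoms: benzenesulfinyl chloride, O=S(Cl)c1ccccc1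
Why: O-sulfinylation of the tertiary propargylic alcohol should give sulfinate 2, whose thermal [2,3]-sigmatropic rearrangement (propargylic sulfinate to allenyl sulfone) is driven by formation of the sulfonyl group; the allene is achiral.

Step 2
Reactants: 3 [(3-methylbuta-1,2-dien-1-yl)sulfonyl]benzene
Product: 4 {[3-methyl-2-(prop-1-en-2-yl)but-2-en-1-yl]sulfonyl}benzene
Conditions: CH2=C(CH3)MgBr (slow addition), CuI (10 mol %), THF, –78 °C to –40 °C; aq NH4Cl at –78 °C
Reagents that add atoms: isopropenylmagnesium bromide, C=C(C)[Mg]Br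
Why: copper-catalysed conjugate addition of the alkenyl Grignard reagent to the central carbon of the allenyl sulfone should give a sulfonyl-stabilised allyl anion, and kinetic protonation at its α-carbon leaves the allylic (β,γ-unsaturated) sulfone with the tetrasubstituted diene in place.

Step 3
Reactants: 4 {[3-methyl-2-(prop-1-en-2-yl)but-2-en-1-yl]sulfonyl}benzene; 5 phenyl vinyl sulfone
Product: 6 rac-{[5-(benzenesulfonyl)-2,6,6-trimethylcyclohex-1-en-1-yl]methanesulfonyl}benzene
Conditions: 5 (3 equiv), BHT (cat.), toluene (2 M), sealed tube, 150 °C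
Reagents that add atoms: none
Why: This is a thermal normal-demand Diels–Alder reaction: the skewed cisoid conformer of diene 4, favoured by the substituents on both inner carbons, adds suprafacially to the electron-poor alkene of 5 through a concerted but asynchronous transition state, in which the bond from the unhindered CH2 terminus to the β-carbon of the vinyl sulfone leads and the bond from the sulfonyl-bearing carbon to the CMe2 terminus follows. The closest known reaction type is the use of phenyl vinyl sulfone as an ethylene equivalent in cycloadditions with 2,3-dialkylbutadienes. The cyclohexene ring is closed by intermolecular [4+2] cycloaddition, ring bonds C3–C4 and C5–C6 arising in the same step and the former central bond of the diene becoming the tetrasubstituted C1=C2 alkene, so the position of the ring alkene is fixed by the mechanism. The only new stereocentre, the sulfonyl-bearing ring carbon, is formed racemic and needs no control because it is erased in step 8. The step needs chemoselectivity only: 4 holds the sole conjugated diene, both sulfonyl regioisomers (the one drawn is favoured by the diene coefficients) converge after desulfonylation, and the [1,5]-hydrogen shift open to the diene at this temperature is degenerate, exchanging the isopropenyl and isopropylidene ends and so returning 4 itself.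

Step 4
Reactants: 7 1,4-dimethoxybenzene; 8 geranyl bromide
Product: 10 2-[(2E)-3,7-dimethylocta-2,6-dien-1-yl]-1,4-dimethoxybenzene, via 2,5-dimethoxyphenyllithium 9 (not isolated)
Conditions: n-BuLi, TMEDA, THF, 0 °C; then 8, –78 °C to rt
Reagents that add atoms: none
Why: ether-directed ortho-lithiation should give aryllithium 9, which displaces the primary allylic bromide by SN2 at C1 of geranyl bromide, so the 2E alkene is carried over unchanged.

Step 5
Reactants: 10 2-[(2E)-3,7-dimethylocta-2,6-dien-1-yl]-1,4-dimethoxybenzene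
Product: 11 (2E,6E)-8-(2,5-dimethoxyphenyl)-2,6-dimethylocta-2,6-dien-1-ol
Conditions: SeO2 (0.3 equiv), t-BuOOH, CH2Cl2, 0 °C to rt
Reagents that add atoms: tert-butyl hydroperoxide, CC(C)(C)OO (terminal oxidant; SeO2, O=[Se]=O, is the catalytic oxygen carrier)
Why: the SeO2 allylic oxidation (ene reaction followed by [2,3]-sigmatropic shift) should attack the more accessible terminal trisubstituted alkene at its E-methyl group, and the [2,3] shift sets the E geometry of the new allylic alcohol.

Step 6
Reactants: 11 (2E,6E)-8-(2,5-dimethoxyphenyl)-2,6-dimethylocta-2,6-dien-1-ol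
Product: 12 2-[(2E,6E)-8-bromo-3,7-dimethylocta-2,6-dien-1-yl]-1,4-dimethoxybenzene
Conditions: CBr4, PPh3, CH2Cl2, 0 °C
Reagents that add atoms: carbon tetrabromide, BrC(Br)(Br)Br
Why: the Appel reaction converts the primary allylic alcohol into the bromide by SN2 displacement of the oxyphosphonium group under neutral conditions, without allylic transposition or loss of the E geometry.

Step 7
Reactants: 6 rac-{[5-(benzenesulfonyl)-2,6,6-trimethylcyclohex-1-en-1-yl]methanesulfonyl}benzene; 12 2-[(2E,6E)-8-bromo-3,7-dimethylocta-2,6-dien-1-yl]-1,4-dimethoxybenzene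
Product: 14 2-[(2E,6E)-9-(benzenesulfonyl)-9-[5-(benzenesulfonyl)-2,6,6-trimethylcyclohex-1-en-1-yl]-3,7-dimethylnona-2,6-dien-1-yl]-1,4-dimethoxybenzene (mixture of diastereomers), via lithiated bis-sulfone 13 (not isolated)
Conditions: n-BuLi (1.05 equiv), THF, –78 °C; then 12, –78 °C to –20 °C
Reagents that add atoms: none
Why: the allylic sulfonyl methylene is more acidic by several pK units and far less hindered than the ring CH(SO2Ph) next to the quaternary carbon, so one equivalent of base should give carbanion 13 selectively, and its SN2 alkylation by the primary allylic bromide (sulfone alkylation) creates a stereocentre that needs no control because step 8 erases it.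

Step 8
Reactants: 14 2-[(2E,6E)-9-(benzenesulfonyl)-9-[5-(benzenesulfonyl)-2,6,6-trimethylcyclohex-1-en-1-yl]-3,7-dimethylnona-2,6-dien-1-yl]-1,4-dimethoxybenzene
Product: 15 2-[(2E,6E)-3,7-dimethyl-9-(2,6,6-trimethylcyclohex-1-en-1-yl)nona-2,6-dien-1-yl]-1,4-dimethoxybenzene
Conditions: Na/Hg (6% Na, excess), Na2HPO4, MeOH/THF, –20 °C to rt
Reagents that add atoms: none
Why: single-electron reductive desulfonylation should cleave both the allylic and the secondary alkyl C–S bond, the allyl anion from the exocyclic sulfone being protonated at its less substituted terminus so that the tetrasubstituted ring alkene stays in place.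

Step 9
Reactants: 15 2-[(2E,6E)-3,7-dimethyl-9-(2,6,6-trimethylcyclohex-1-en-1-yl)nona-2,6-dien-1-yl]-1,4-dimethoxybenzene
Product: 17 jaspaquinol, via quinone 16 (not isolated)
Conditions: (NH4)2Ce(NO3)6, MeCN/H2O, 0 °C; then aq Na2S2O4, Et2O, rt
Reagents that add atoms: water, O
Why: oxidative demethylation of the hydroquinone dimethyl ether by tetravalent cerium (quinone oxygens from water, methanol released) should give benzoquinone 16 without touching the isolated alkenes at 0 °C, and dithionite reduces it to the hydroquinone in the same work-up.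

Compound list
1 | 2-methylbut-3-yn-2-ol | CC(C)(O)C#C | starting material
2 | 2-methylbut-3-yn-2-yl benzenesulfinate (racemic at sulfur) | CC(C)(OS(=O)c1ccccc1)C#C | intermediate
3 | [(3-methylbuta-1,2-dien-1-yl)sulfonyl]benzene | CC(C)=C=CS(=O)(=O)c1ccccc1 | intermediate
4 | {[3-methyl-2-(prop-1-en-2-yl)but-2-en-1-yl]sulfonyl}benzene | CC(C)=C(CS(=O)(=O)c1ccccc1)C(C)=C | intermediate
5 | phenyl vinyl sulfone, (ethenylsulfonyl)benzene | C=CS(=O)(=O)c1ccccc1 | starting material
6 | rac-{[5-(benzenesulfonyl)-2,6,6-trimethylcyclohex-1-en-1-yl]methanesulfonyl}benzene | CC1=C(CS(=O)(=O)c2ccccc2)C(C)(C)C(S(=O)(=O)c2ccccc2)CC1 | intermediate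
7 | 1,4-dimethoxybenzene | COc1ccc(OC)cc1 | starting material
8 | geranyl bromide, (2E)-1-bromo-3,7-dimethylocta-2,6-diene | CC(C)=CCC/C(C)=C/CBr | starting material
9 | 2,5-dimethoxyphenyllithium | [Li]c1cc(OC)ccc1OC | intermediate
10 | 2-[(2E)-3,7-dimethylocta-2,6-dien-1-yl]-1,4-dimethoxybenzene | COc1ccc(OC)c(C/C=C(\C)CCC=C(C)C)c1 | intermediate
11 | (2E,6E)-8-(2,5-dimethoxyphenyl)-2,6-dimethylocta-2,6-dien-1-ol | COc1ccc(OC)c(C/C=C(\C)CC/C=C(\C)CO)c1 | intermediate
12 | 2-[(2E,6E)-8-bromo-3,7-dimethylocta-2,6-dien-1-yl]-1,4-dimethoxybenzene | COc1ccc(OC)c(C/C=C(\C)CC/C=C(\C)CBr)c1 | intermediate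
13 | lithio derivative of 6 at the exocyclic sulfonyl carbon | [Li]C(S(=O)(=O)c1ccccc1)C1=C(C)CCC(S(=O)(=O)c2ccccc2)C1(C)C | intermediate
14 | 2-[(2E,6E)-9-(benzenesulfonyl)-9-[5-(benzenesulfonyl)-2,6,6-trimethylcyclohex-1-en-1-yl]-3,7-dimethylnona-2,6-dien-1-yl]-1,4-dimethoxybenzene (mixture of diastereomers) | COc1ccc(OC)c(C/C=C(\C)CC/C=C(\C)CC(S(=O)(=O)c2ccccc2)C2=C(C)CCC(S(=O)(=O)c3ccccc3)C2(C)C)c1 | intermediate
15 | 2-[(2E,6E)-3,7-dimethyl-9-(2,6,6-trimethylcyclohex-1-en-1-yl)nona-2,6-dien-1-yl]-1,4-dimethoxybenzene | COc1ccc(OC)c(C/C=C(\C)CC/C=C(\C)CCC2=C(C)CCCC2(C)C)c1 | intermediate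
16 | 2-[(2E,6E)-3,7-dimethyl-9-(2,6,6-trimethylcyclohex-1-en-1-yl)nona-2,6-dien-1-yl]cyclohexa-2,5-diene-1,4-dione | O=C1C=CC(=O)C(C/C=C(\C)CC/C=C(\C)CCC2=C(C)CCCC2(C)C)=C1 | intermediate
17 | jaspaquinol, 2-[(2E,6E)-3,7-dimethyl-9-(2,6,6-trimethylcyclohex-1-en-1-yl)nona-2,6-dien-1-yl]benzene-1,4-diol | Oc1ccc(O)c(C/C=C(\C)CC/C=C(\C)CCC2=C(C)CCCC2(C)C)c1 | target

Total step count: 9. Longest linear sequence: 6 steps (steps 1–3 then 7–9, or steps 4–6 then 7–9).

Steps most likely to fail

Step 3. The cycloaddition may be too slow, because the Z-methyl group of the CMe2 terminus destabilises the cisoid diene conformer; at the temperature then needed, 1,3-migration of the allylic sulfonyl group and polymerisation of the dienophile may take over. The fallback sets out from 4 and replaces the thermal cycloaddition by a Lewis-acid-promoted, strongly asynchronous one, which tolerates Z-substituted dienes because bonding to the unhindered CH2 terminus runs far ahead. Acrolein with BF3·OEt2 in CH2Cl2 at –78 °C should give rac-2,2,4-trimethyl-3-[(phenylsulfonyl)methyl]cyclohex-3-ene-1-carbaldehyde F1. Decarbonylation with stoichiometric RhCl(PPh3)3 in refluxing toluene would then give {[(2,6,6-trimethylcyclohex-1-en-1-yl)methyl]sulfonyl}benzene F2. Deprotonation with n-BuLi (THF, –78 °C) gives its lithio derivative F3, alkylation with 12 gives the monosulfone 2-[(2E,6E)-9-(benzenesulfonyl)-3,7-dimethyl-9-(2,6,6-trimethylcyclohex-1-en-1-yl)nona-2,6-dien-1-yl]-1,4-dimethoxybenzene F4, and Na/Hg in buffered MeOH/THF brings the route back at 15.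

Step 2. The Grignard reagent may deprotonate the allenyl sulfone at its α-carbon instead of adding. Addition may also be slow, because a γ-methyl group screens each face of the central allene carbon, and protonation at the γ-carbon would lead to the conjugated vinyl sulfone. The fallback sets out from 3 and separates the two events. Hydroiodination with NaI in AcOH (conjugate addition of the small iodide, then protonation) should give [(2-iodo-3-methylbut-2-en-1-yl)sulfonyl]benzene F5. A Suzuki–Miyaura coupling with isopropenylboronic acid pinacol ester (Pd(PPh3)4, K3PO4, THF/H2O, 50 °C) then returns to 4.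

Step 5. The ene reaction of SeO2 may fail to discriminate between the two trisubstituted alkenes of 10, attacking the allylic CH2 of the inner alkene, and the alcohol may be over-oxidised to the enal. The fallback moves the oxidation to commercially available geranyl acetate, whose acetoxy group deactivates the proximal alkene, and sets out from 13 (made from 6 as in step 7). SeO2/t-BuOOH should give (2E,6E)-8-hydroxy-3,7-dimethylocta-2,6-dien-1-yl acetate F6, and CBr4/PPh3 gives (2E,6E)-8-bromo-3,7-dimethylocta-2,6-dien-1-yl acetate F7. Alkylation of 13 with this bromide (THF, –78 °C) gives (2E,6E)-9-(benzenesulfonyl)-9-[5-(benzenesulfonyl)-2,6,6-trimethylcyclohex-1-en-1-yl]-3,7-dimethylnona-2,6-dien-1-yl acetate F8. A palladium-catalysed allyl–aryl coupling of the primary allylic acetate with 2,5-dimethoxyphenylboronic acid (Pd2(dba)3, PPh3, KF, THF, 50 °C) installs the arene at the terminal carbon and returns to 14. The hindered, tetrasubstituted allylic sulfone is expected to ionise far more slowly than the primary acetate.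

Further compounds
F1 | step 3 | rac-2,2,4-trimethyl-3-[(phenylsulfonyl)methyl]cyclohex-3-ene-1-carbaldehyde | CC1=C(CS(=O)(=O)c2ccccc2)C(C)(C)C(C=O)CC1
F2 | step 3 | {[(2,6,6-trimethylcyclohex-1-en-1-yl)methyl]sulfonyl}benzene | CC1=C(CS(=O)(=O)c2ccccc2)C(C)(C)CCC1
F3 | step 3 | lithio derivative of F2 at the sulfonyl carbon | [Li]C(S(=O)(=O)c1ccccc1)C1=C(C)CCCC1(C)C
F4 | step 3 | 2-[(2E,6E)-9-(benzenesulfonyl)-3,7-dimethyl-9-(2,6,6-trimethylcyclohex-1-en-1-yl)nona-2,6-dien-1-yl]-1,4-dimethoxybenzene | COc1ccc(OC)c(C/C=C(\C)CC/C=C(\C)CC(S(=O)(=O)c2ccccc2)C2=C(C)CCCC2(C)C)c1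
F5 | step 2 | [(2-iodo-3-methylbut-2-en-1-yl)sulfonyl]benzene | CC(C)=C(I)CS(=O)(=O)c1ccccc1
F6 | step 5 | (2E,6E)-8-hydroxy-3,7-dimethylocta-2,6-dien-1-yl acetate | CC(=O)OC/C=C(\C)CC/C=C(\C)CO
F7 | step 5 | (2E,6E)-8-bromo-3,7-dimethylocta-2,6-dien-1-yl acetate | CC(=O)OC/C=C(\C)CC/C=C(\C)CBr
F8 | step 5 | (2E,6E)-9-(benzenesulfonyl)-9-[5-(benzenesulfonyl)-2,6,6-trimethylcyclohex-1-en-1-yl]-3,7-dimethylnona-2,6-dien-1-yl acetate | CC(=O)OC/C=C(\C)CC/C=C(\C)CC(S(=O)(=O)c1ccccc1)C1=C(C)CCC(S(=O)(=O)c2ccccc2)C1(C)C
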